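**Retrosynthetic overview**
- Feature: the core is a bicyclo[3.3.1]nonane with bridgeheads C1 and C5, bridge C9, and the arms C2–C3–C4 and C6–C7–C8. Its ring B bond C1–C8 joins two fully substituted carbons. With the C1 prenyl, the C3 aroyl and the C2 oxygen removed, cutting C1–C8 leaves ring A (C1–C2–C3–C4–C5–C9) as a mirror-symmetric 1,5-dimethoxycyclohexa-1,4-diene whose sp3 carbon is C5. C8 becomes the tertiary oxirane carbon of an epoxygeranyl chain on C5.
- Late disconnections, last first: C4–OMe and ArO–Si (hydroxide); C3–aroyl (vinyl lithiation); C7 prenyl cut at CH2–CH= (B-alkyl Suzuki) back to C7=CH2 and a C7 ketone; C1–prenyl (bridgehead lithiation); the C9–O–C7 bridge; C2=O (allylic oxidation, placed before the ketal is opened).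
- Key disconnection: C1–C8 and the C9–O–C7 ketal bridge. Both form in one operation when a silyl triflate opens the epoxide and one of the two enol ethers attacks.
- Precursor: two lithiation–alkylations of the dimethoxydiene, first with prenyl bromide, then with the bromide of (2R,3R)-epoxygeraniol (Sharpless epoxidation with the D-tartrate).
- Ring order: ring A is bought as the diene. Ring B and a temporary oxa-bridge close together in the key step, and the oxa-bridge is opened again later.

Key step: step 5

Numbering and terms: target numbering is used for all bicyclic compounds. Ring B is C1–C9–C5–C6–C7–C8. "Exo" means on the C9 side of ring B and "endo" means on the side of the C2–C4 arm. The target is (1S,5S,7S,8S): the C7 prenyl and the C8 homoprenyl are on the endo side, and the C8 methyl is on the exo side.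

Assumption: the C2 and C4 enol tautomers of the final β-triketone interconvert freely, so the product of step 19 is written as the tautomer of the target SMILES.

**Step 1**
Reactants: 1 geraniol
Product: 2 (2R,3R)-2,3-epoxygeraniol
Conditions: Ti(OiPr)4 (5 mol %), D-(−)-diethyl tartrate (6 mol %), t-BuOOH, 4 Å MS, CH2Cl2, −20 °C
Reagents that add atoms: tert-butyl hydroperoxide, CC(C)(C)OO
Why: Sharpless asymmetric epoxidation is directed by the allylic hydroxyl, so only the 2,3-alkene reacts, and the D-(−)-tartrate catalyst delivers oxygen to the face that gives the (2R,3R)-oxirane (future C7 and C8), the only stereocentres set by an external chiral agent.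

**Step 2**
Reactants: 2 (2R,3R)-2,3-epoxygeraniol
Product: 4 epoxygeranyl bromide (2S,3R; same spatial arrangement as 2), via epoxygeranyl mesylate 3 (not isolated)
Conditions: MsCl, Et3N, CH2Cl2, −20 °C; then LiBr, THF, 0 °C → rt
Reagents that add atoms: lithium bromide, [Li+].[Br-]
Why: Mesylation and SN2 displacement by bromide (Finkelstein-type) occur only at the primary carbon under non-acidic conditions, so the oxirane and both of its stereocentres are untouched.

**Step 3**
Reactants: 5 1,5-dimethoxycyclohexa-1,4-diene; 6 prenyl bromide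
Product: 8 1,5-dimethoxy-6-prenylcyclohexa-1,4-diene, via 6-lithio-1,5-dimethoxycyclohexadiene 7 (not isolated)
Conditions: t-BuLi, THF, −78 °C; then 6, −78 °C → rt
Reagents that add atoms: none
Why: Lithiation of the doubly allylic C–H between the two methoxy-bearing carbons gives a cyclohexadienyl anion, which is alkylated by SN2 at its central carbon and so keeps the unconjugated bis-enol ether.

**Step 4**
Reactants: 8 1,5-dimethoxy-6-prenylcyclohexa-1,4-diene; 4 epoxygeranyl bromide
Product: 10 1,5-dimethoxy-6-prenyl-6-[(2R,3R)-2,3-epoxygeranyl]cyclohexa-1,4-diene, via 6-lithio-6-prenyl diene 9 (not isolated)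
Conditions: s-BuLi, THF, −78 → −30 °C; then 4, −78 → 0 °C
Reagents that add atoms: none
Why: A second lithiation–alkylation at the same carbon works because the primary bromide next to the oxirane is a far better SN2 partner than either oxirane carbon; the new quaternary carbon (future C5) bears two identical enol ether arms and is not yet a stereocentre.

**Step 5**
Reactants: 10 1,5-dimethoxy-6-prenyl-6-[(2R,3R)-2,3-epoxygeranyl]cyclohexa-1,4-diene
Product: 12 bridged C9 mixed ketal of the bicyclic core bearing the C4 methyl enol ether (1S,5S,7R,8R,9R), via C7-silyloxy C9-oxocarbenium triflate 11 (not isolated)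
Conditions: TMSOTf (0.3 equiv), 2,6-lutidine (0.5 equiv), CH2Cl2 (dilute), −78 °C; then Et3N, aq NaHCO3
Reagents that add atoms: none
Why: Silylation of the oxirane oxygen polarises the C8–O bond, carbon C1 of one methyl enol ether attacks tertiary C8 anti to the departing oxygen to form C1–C8 and the O-methyl oxocarbenium ion 11, and the C7 silyl ether oxygen then adds to C9 and gives the silyl group back, so the promoter turns over. The closest known reaction type is the Lewis-acid epoxide-opening cation–olefin cyclisation terminated by an enol ether, which is established for bicyclo[3.3.1]nonane cores of this family. Ring B (C1, C9, C5, C6, C7, C8) closes in a 6-(enolendo)-endo-tet mode, since both oxirane carbons and both enol ether carbons end up inside the new ring, and this is feasible because tertiary C8 carries much of the positive charge; the oxa-bridge (O, C7, C6, C5, C9) closes 5-exo-trig on the oxocarbenium ion. C7 keeps the oxirane configuration and C8 is inverted by the anti attack (methyl exo, homoprenyl on the endo side); C1 and C5 follow from the chair-like array that holds the C7–O bond equatorial and lets only one of the two diastereotopic enol ethers reach the back of C8; C9 is fixed because the C7 oxygen can reach it only from the ring B side, away from the C2–C4 arm. The step needs group selectivity between the enol ethers, regioselectivity for C8 over C7, and chemoselectivity over the two trisubstituted alkenes. These are secured, in the same order, by the fact that attack of the other enol ether demands a boat-like array leaving the oxygen endo and unable to close the ketal, by the tertiary against secondary nature of the oxirane carbons, and by the far higher nucleophilicity of an enol ether, while 2,6-lutidine keeps the medium free of acid so the C4 enol ether survives.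

**Step 6**
Reactants: 12 bridged C9 mixed ketal with C4 methyl enol ether
Product: 13 C2-oxo ketal (vinylogous methyl ester C2=O/C3=C4–OMe)
Conditions: PhI(OAc)2, t-BuOOH, K2CO3 (0.5 equiv), EtOAc, −20 °C
Reagents that add atoms: tert-butyl hydroperoxide, CC(C)(C)OO
Why: Radical allylic C–H oxidation by tert-butylperoxy radicals (allyl peroxide, then Kornblum–DeLaMare-type collapse) should pick the C2 methylene because its radical is delocalised onto methoxy-bearing C4, and doing it now turns the acid-labile enol ether into a robust vinylogous ester before the ketal is opened.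

**Step 7**
Reactants: 13 C2-oxo ketal
Product: 15 C3-trimethylsilyl C2-oxo ketal, via C3-lithio vinylogous ester 14 (not isolated)
Conditions: LiTMP, TMSCl (in situ quench), THF, −78 °C
Reagents that add atoms: chlorotrimethylsilane, C[Si](C)(C)Cl
Why: Vinylic lithiation of the β-methoxy enone at C3, its kinetically most acidic site, with in situ silyl trapping blocks C3 so that the later strong-base step can act only at C1.

**Step 8**
Reactants: 15 C3-trimethylsilyl C2-oxo ketal
Product: 17 C7-exo-hydroxy C9-ketone (may rest partly as its C9 hemiketal), via C7 borinate C9 bromo ether 16 (not isolated)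
Conditions: BrBMe2, CH2Cl2, −78 °C; then Et3N, sat. aq NaHCO3, THF
Reagents that add atoms: water, O
Why: In this boron-halide ketal cleavage the Lewis acid binds the bridging oxygen and the C9–O bond breaks with help from the methoxy group (loss of methoxy would need a bridgehead oxocarbenium ion in the 7-oxanorbornane unit); hydrolysis of 16 on work-up then frees the C9 ketone and the C7 alcohol with the C7–O bond, the alkenes and the vinylogous ester intact.

**Step 9**
Reactants: 17 C7-exo-hydroxy C9-ketone
Product: 18 C7-exo triethylsilyl ether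
Conditions: TESOTf, 2,6-lutidine, CH2Cl2, −78 → 0 °C
Reagents that add atoms: triethylsilyl triflate, CC[Si](CC)(CC)OS(=O)(=O)C(F)(F)F
Why: Silyl ether formation under non-basic conditions masks the hydroxyl, which in step 10 would consume base and, as its alkoxide, could add to C9 and start a retro-Claisen cleavage.

**Step 10**
Reactants: 18 C7-exo triethylsilyl ether; 6 prenyl bromide
Product: 20 C1-prenyl C7-exo triethylsilyl ether, via C1-lithio bridgehead carbanion 19 (not isolated)
Conditions: LiTMP, THF, −78 → 0 °C; then 6 (excess), −78 °C → rt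
Reagents that add atoms: none
Why: In this bridgehead lithiation–alkylation, with C3 silylated and C5 quaternary, the only acidic C–H left is C1–H between the C2 and C9 carbonyls, and the pyramidal bridgehead carbanion is captured by the allylic bromide with necessarily retained configuration, completing the C1/C8 vicinal quaternary pair.

**Step 11**
Reactants: 20 C1-prenyl C7-exo triethylsilyl ether
Product: 21 C1-prenyl C7-exo alcohol (C3–SiMe3 kept; may rest partly as its C9 hemiketal)
Conditions: HF·pyridine, pyridine, THF, 0 °C
Reagents that add atoms: none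
Why: Acidic fluoride desilylation removes the O–SiEt3 group without ever forming the C7 alkoxide, and the C3–SiMe3 bond should persist under the pyridine-buffered conditions.

**Step 12**
Reactants: 21 C1-prenyl C7-exo alcohol
Product: 22 C7 ketone
Conditions: Dess–Martin periodinane, CH2Cl2, rt
Reagents that add atoms: none
Why: Dess–Martin oxidation drains the open hydroxy ketone from its hemiketal equilibrium under nearly neutral conditions that leave the trisubstituted alkenes and the vinylsilane alone.

**Step 13**
Reactants: 22 C7 ketone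
Product: 23 C7 exocyclic methylene compound (C3–SiMe3)
Conditions: Ph3PCH3Br, KN(SiMe3)2, THF–toluene, 0 → 50 °C
Reagents that add atoms: methyltriphenylphosphonium bromide, C[P+](c1ccccc1)(c1ccccc1)c1ccccc1.[Br-]
Why: Wittig methylenation should hit C7 only, because C9 now lies between two quaternary bridgeheads and C2 is a deactivated vinylogous ester next to quaternary C1, and no stereocentre next to C7 can epimerise since C8 is quaternary.

**Step 14**
Reactants: 23 C7 exocyclic methylene compound (C3–SiMe3)
Product: 24 C7 exocyclic methylene compound (C3–H)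
Conditions: TBAF, THF, 0 °C
Reagents that add atoms: none
Why: Fluoride-induced protodesilylation of the α-silyl enone frees C3–H at a stage where no hydroxyl group or enolisable ketone is present that basic fluoride could harm.

**Step 15**
Reactants: 24 C7 exocyclic methylene compound (C3–H); 25 1-bromo-2-methylprop-1-ene
Product: 27 C7-endo-prenyl vinylogous methyl ester, via C7-endo B-alkyl-9-BBN 26 (not isolated)
Conditions: 9-BBN, THF, rt → 40 °C; then 25, Pd(dppf)Cl2 (5 mol %), aq K3PO4, DMF, rt → 50 °C
Reagents that add atoms: none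
Why: In this hydroboration followed by B-alkyl Suzuki–Miyaura coupling, 9-BBN adds to the 1,1-disubstituted C7=CH2 much faster than to the three trisubstituted alkenes or the shielded carbonyls, boron goes to the CH2 terminus and hydrogen to C7 from the exo face (the endo face is closed by the C2–C4 arm of the chair–chair core), so the CH2–B arm and, after coupling at that carbon, the prenyl group stand endo, which is the (7S) configuration of the target.

**Step 16**
Reactants: 28 3-hydroxybenzoic acid
Product: 29 tert-butyldimethylsilyl 3-(tert-butyldimethylsilyloxy)benzoate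
Conditions: TBSCl (2.2 equiv), imidazole, DMF, rt
Reagents that add atoms: tert-butyldimethylsilyl chloride, CC(C)(C)[Si](C)(C)Cl
Why: Standard silylation caps both acidic OH groups, giving a phenol protection that tolerates the organolithium step and falls off under the final hydroxide conditions.

**Step 17**
Reactants: 29 tert-butyldimethylsilyl 3-(tert-butyldimethylsilyloxy)benzoate
Product: 30 3-(tert-butyldimethylsilyloxy)benzoyl chloride
Conditions: (COCl)2, DMF (cat.), CH2Cl2, 0 °C → rt
Reagents that add atoms: oxalyl chloride, O=C(Cl)C(=O)Cl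
Why: Silyl esters are converted directly into acid chlorides by the Vilsmeier-type chloroiminium reagent under neutral conditions, which spares the aryl silyl ether.

**Step 18**
Reactants: 27 C7-endo-prenyl vinylogous methyl ester; 30 3-(tert-butyldimethylsilyloxy)benzoyl chloride
Product: 32 C3-aroyl vinylogous methyl ester (aryl OTBS), via C3-lithio vinylogous ester 31 (not isolated)
Conditions: LiTMP, THF, −78 °C; then 30, −78 → −40 °C
Reagents that add atoms: none
Why: In this vinylic lithiation–acylation, with both bridgeheads quaternary, C3–H of the β-methoxy enone is the only site the amide base can deprotonate, and the acylated product has no acidic hydrogen that could consume a second equivalent.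

**Step 19**
Reactants: 32 C3-aroyl vinylogous methyl ester (aryl OTBS)
Product: 34 target CNP0406274.1 (1S,5S,7S,8S), via dilithium enolate phenolate 33 (not isolated)
Conditions: LiOH, 1,4-dioxane–H2O, 90 °C; then 1 M HCl to pH 3, 0 °C
Reagents that add atoms: lithium hydroxide, [Li+].[OH-]
Why: Hydroxide addition–elimination at C4 of the doubly activated vinylogous ester and hydroxide cleavage of the aryl silyl ether occur together, the delocalised enolate formed shields C2 and C9 from retro-Claisen attack, and none of the four stereocentres (three quaternary, C7 not next to a carbonyl) can epimerise.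

**Compound list**
1 | geraniol, (E)-3,7-dimethylocta-2,6-dien-1-ol | CC(C)=CCC/C(C)=C/CO | starting material
2 | (2R,3R)-2,3-epoxygeraniol | OC[C@H]1O[C@]1(C)CCC=C(C)C | intermediate
3 | (2R,3R)-2,3-epoxygeranyl mesylate (not isolated) | CS(=O)(=O)OC[C@H]1O[C@]1(C)CCC=C(C)C | intermediate
4 | (2S,3R)-2-(bromomethyl)-3-methyl-3-(4-methylpent-3-enyl)oxirane (epoxygeranyl bromide) | BrC[C@H]1O[C@]1(C)CCC=C(C)C | intermediate
5 | 1,5-dimethoxycyclohexa-1,4-diene | COC1=CCC=C(OC)C1 | starting material
6 | prenyl bromide, 1-bromo-3-methylbut-2-ene | CC(C)=CCBr | starting material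
7 | 6-lithio-1,5-dimethoxycyclohexa-1,4-diene (not isolated) | [Li]C1C(OC)=CCC=C1OC | intermediate
8 | 1,5-dimethoxy-6-prenylcyclohexa-1,4-diene | COC1=CCC=C(OC)C1CC=C(C)C | intermediate
9 | 6-lithio-1,5-dimethoxy-6-prenylcyclohexa-1,4-diene (not isolated) | [Li]C1(CC=C(C)C)C(OC)=CCC=C1OC | intermediate
10 | 1,5-dimethoxy-6-prenyl-6-[(2R,3R)-2,3-epoxygeranyl]cyclohexa-1,4-diene (key-step precursor) | COC1=CCC=C(OC)C1(CC=C(C)C)C[C@H]2O[C@]2(C)CCC=C(C)C | intermediate
11 | bicyclic C9 O-methyl oxocarbenium triflate with C7-exo OSiMe3 (not isolated) | CC(C)=CCC[C@@]1(C)[C@H](O[Si](C)(C)C)C[C@]2(CC=C(C)C)C(=[O+]C)[C@H]1CC=C2OC.[O-]S(=O)(=O)C(F)(F)F | intermediate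
12 | (1S,5S,7R,8R,9R)-7,9-epoxy-4,9-dimethoxy-8-methyl-8-homoprenyl-5-prenylbicyclo[3.3.1]non-3-ene; C7–O exo, C8 methyl exo (key-step product) | CC(C)=CCC[C@@]1(C)[C@H]3C[C@]2(CC=C(C)C)[C@](OC)(O3)[C@H]1CC=C2OC | intermediate
13 | C2 ketone of 12 (vinylogous methyl ester, ketal intact) | CC(C)=CCC[C@@]1(C)[C@H]3C[C@]2(CC=C(C)C)[C@](OC)(O3)[C@H]1C(=O)C=C2OC | intermediate
14 | C3-lithio derivative of 13 (not isolated) | CC(C)=CCC[C@@]1(C)[C@H]3C[C@]2(CC=C(C)C)[C@](OC)(O3)[C@H]1C(=O)C([Li])=C2OC | intermediate
15 | C3-trimethylsilyl derivative of 13 | CC(C)=CCC[C@@]1(C)[C@H]3C[C@]2(CC=C(C)C)[C@](OC)(O3)[C@H]1C(=O)C([Si](C)(C)C)=C2OC | intermediate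
16 | C7-exo dimethylborinate, C9 bromo(methoxy) compound, C9 configuration open (not isolated) | CC(C)=CCC[C@@]1(C)[C@H](OB(C)C)C[C@]2(CC=C(C)C)C(Br)(OC)[C@H]1C(=O)C([Si](C)(C)C)=C2OC | intermediate
17 | 7-exo-hydroxy-4-methoxy-8-methyl-8-homoprenyl-5-prenyl-3-trimethylsilylbicyclo[3.3.1]non-3-ene-2,9-dione | CC(C)=CCC[C@@]1(C)[C@H](O)C[C@]2(CC=C(C)C)C(=O)[C@H]1C(=O)C([Si](C)(C)C)=C2OC | intermediate
18 | C7-exo triethylsilyl ether of 17 | CC(C)=CCC[C@@]1(C)[C@H](O[Si](CC)(CC)CC)C[C@]2(CC=C(C)C)C(=O)[C@H]1C(=O)C([Si](C)(C)C)=C2OC | intermediate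
19 | C1-lithio derivative of 18 (not isolated) | CC(C)=CCC[C@@]1(C)[C@H](O[Si](CC)(CC)CC)C[C@]2(CC=C(C)C)C(=O)[C@@]1([Li])C(=O)C([Si](C)(C)C)=C2OC | intermediate
20 | C1-prenyl derivative of 18 | CC(C)=CCC[C@@]1(C)[C@H](O[Si](CC)(CC)CC)C[C@]2(CC=C(C)C)C(=O)[C@@]1(CC=C(C)C)C(=O)C([Si](C)(C)C)=C2OC | intermediate
21 | C7-exo alcohol from 20 (C3–SiMe3 kept) | CC(C)=CCC[C@@]1(C)[C@H](O)C[C@]2(CC=C(C)C)C(=O)[C@@]1(CC=C(C)C)C(=O)C([Si](C)(C)C)=C2OC | intermediate
22 | 2,7,9-trione, C4 methyl enol ether, C3–SiMe3 | CC(C)=CCC[C@@]1(C)C(=O)C[C@]2(CC=C(C)C)C(=O)[C@@]1(CC=C(C)C)C(=O)C([Si](C)(C)C)=C2OC | intermediate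
23 | 7-methylene compound, C3–SiMe3 | CC(C)=CCC[C@@]1(C)C(=C)C[C@]2(CC=C(C)C)C(=O)[C@@]1(CC=C(C)C)C(=O)C([Si](C)(C)C)=C2OC | intermediate
24 | 7-methylene compound, C3–H | CC(C)=CCC[C@@]1(C)C(=C)C[C@]2(CC=C(C)C)C(=O)[C@@]1(CC=C(C)C)C(=O)C=C2OC | intermediate
25 | 1-bromo-2-methylprop-1-ene | CC(C)=CBr | starting material
26 | C7-endo (9-borabicyclo[3.3.1]nonan-9-yl)methyl compound (not isolated) | CC(C)=CCC[C@@]1(C)[C@@H](CB3C4CCCC3CCC4)C[C@]2(CC=C(C)C)C(=O)[C@@]1(CC=C(C)C)C(=O)C=C2OC | intermediate
27 | 4-methoxy-8-methyl-8-homoprenyl-1,5,7-endo-triprenylbicyclo[3.3.1]non-3-ene-2,9-dione | CC(C)=CCC[C@@]1(C)[C@@H](CC=C(C)C)C[C@]2(CC=C(C)C)C(=O)[C@@]1(CC=C(C)C)C(=O)C=C2OC | intermediate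
28 | 3-hydroxybenzoic acid | OC(=O)c1cccc(O)c1 | starting material
29 | tert-butyldimethylsilyl 3-(tert-butyldimethylsilyloxy)benzoate | CC(C)(C)[Si](C)(C)OC(=O)c1cccc(O[Si](C)(C)C(C)(C)C)c1 | intermediate
30 | 3-(tert-butyldimethylsilyloxy)benzoyl chloride | O=C(Cl)c1cccc(O[Si](C)(C)C(C)(C)C)c1 | intermediate
31 | C3-lithio derivative of 27 (not isolated) | CC(C)=CCC[C@@]1(C)[C@@H](CC=C(C)C)C[C@]2(CC=C(C)C)C(=O)[C@@]1(CC=C(C)C)C(=O)C([Li])=C2OC | intermediate
32 | C3-[3-(tert-butyldimethylsilyloxy)benzoyl] derivative of 27 | CC(C)=CCC[C@@]1(C)[C@@H](CC=C(C)C)C[C@]2(CC=C(C)C)C(=O)[C@@]1(CC=C(C)C)C(=O)C(C(=O)c1cccc(O[Si](C)(C)C(C)(C)C)c1)=C2OC | intermediate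
33 | dilithium enolate phenolate of the target (not isolated) | CC(C)=CCC[C@@]1(C)[C@@H](CC=C(C)C)C[C@]2(CC=C(C)C)C(=O)[C@@]1(CC=C(C)C)C(=O)C(C(=O)c1cccc([O-])c1)=C2[O-].[Li+].[Li+] | intermediate
34 | (1S,5S,7S,8S)-4-hydroxy-3-(3-hydroxybenzoyl)-8-methyl-1,5,7-tris(3-methylbut-2-enyl)-8-(4-methylpent-3-enyl)bicyclo[3.3.1]non-3-ene-2,9-dione | CC(C)=CCC[C@@]1(C)[C@@H](CC=C(C)C)C[C@]2(CC=C(C)C)C(=O)[C@@]1(CC=C(C)C)C(=O)C(C(=O)c1cccc(O)c1)=C2O | target

**Step count**
- Total step count: 19.
- Longest linear sequence: 16 (steps 1, 2, 4–15, 18, 19, from geraniol).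

**Steps most likely to fail**

1. Step 10. Capture of the bridgehead carbanion may be too slow next to quaternary C8. The proton would then return on work-up, and the excess amide base would consume the bromide.
   - The fallback sets out from 18 and comes back at 20.
   - Compound 18 is lithiated as in step 10, and carbanion 19 is quenched with I2, a small and fast electrophile, to give the bridgehead iodide F1.
   - A Keck radical allylation follows (Bu3SnCH2CH=CH2 in large excess to outrun 5-exo closure onto the homoprenyl alkene, Et3B, air, benzene, rt). It forms the C1–C bond through the bridgehead radical, which is little affected by crowding, and gives the C1-allyl compound F2.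
   - Cross metathesis with 2-methylbut-2-ene (second-generation Grubbs catalyst, CH2Cl2, 40 °C) is degenerate for the prenyl and homoprenyl groups. It turns allyl into prenyl and gives 20.

2. Step 15. Transmetalation of the endo, β-branched B-alkyl group may be slow and lead to protodeboronation. Some hydroboration of the trisubstituted alkenes may also occur and cannot be removed in a one-pot process.
   - The fallback sets out from 26 (made from 24 as in step 15) and comes back at 27.
   - The borane is oxidised with NaBO3·4H2O (THF–H2O, rt) to the isolable C7-endo hydroxymethyl compound F4, which can be purified.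
   - An Appel-type iodination (I2, PPh3, imidazole, CH2Cl2, 0 °C) gives the primary iodide F5.
   - Zinc insertion (Zn dust, LiCl, THF, rt), which tolerates the ketones, gives the alkylzinc iodide F6.
   - Negishi coupling with 25 (Pd(PPh3)4, THF, 40 °C) closes the prenyl group and gives 27.

3. Step 13. The basic ylide may enolise the C7 ketone towards C6 instead of adding, because quaternary C8 slows attack at the carbonyl.
   - The fallback sets out from 22 and comes back at 23.
   - The weakly basic organocerium reagent from Me3SiCH2Li and CeCl3 (THF, −78 °C) adds to C7 from the exo face and gives the β-hydroxysilane F3.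
   - Peterson elimination (KN(SiMe3)2, THF, 0 °C → rt) expels silanolate and gives the exocyclic methylene compound 23.

**Further compounds**
F1 | step 10 | C1 bridgehead iodide of 18 | CC(C)=CCC[C@@]1(C)[C@H](O[Si](CC)(CC)CC)C[C@]2(CC=C(C)C)C(=O)[C@@]1(I)C(=O)C([Si](C)(C)C)=C2OC
F2 | step 10 | C1-allyl derivative of 18 | CC(C)=CCC[C@@]1(C)[C@H](O[Si](CC)(CC)CC)C[C@]2(CC=C(C)C)C(=O)[C@@]1(CC=C)C(=O)C([Si](C)(C)C)=C2OC
F3 | step 13 | C7-endo-hydroxy C7-exo-(trimethylsilylmethyl) adduct of 22 | CC(C)=CCC[C@@]1(C)[C@](O)(C[Si](C)(C)C)C[C@]2(CC=C(C)C)C(=O)[C@@]1(CC=C(C)C)C(=O)C([Si](C)(C)C)=C2OC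
F4 | step 15 | C7-endo hydroxymethyl compound | CC(C)=CCC[C@@]1(C)[C@@H](CO)C[C@]2(CC=C(C)C)C(=O)[C@@]1(CC=C(C)C)C(=O)C=C2OC
F5 | step 15 | C7-endo iodomethyl compound | CC(C)=CCC[C@@]1(C)[C@@H](CI)C[C@]2(CC=C(C)C)C(=O)[C@@]1(CC=C(C)C)C(=O)C=C2OC
F6 | step 15 | C7-endo (iodozincio)methyl compound | CC(C)=CCC[C@@]1(C)[C@@H](C[Zn]I)C[C@]2(CC=C(C)C)C(=O)[C@@]1(CC=C(C)C)C(=O)C=C2OC
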